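The data come from a simulation for substances that don't exist; the scatter is artificial.

**Task.** Read the plateau twice. The flask asked about is the ash run carried on, so the readings of ash are its own history; elm is a separate, earlier run.

the same everywhere: free catalyst 1.2 mM
- ash: starting material 0.10 M; partner 0.20 M; scavenger 0.12 M; temperature 0 °C; the very flask that is asked about, followed so far
- elm: starting material 0.050 M; partner 0.20 M; scavenger 0.12 M; temperature 6 °C; run made earlier
- flask: starting material 0.10 M; partner 0.200 M; scavenger 0.120 M; temperature 0 °C; time 8.0 d

| run | time / d | target / % | starting material / % |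
|---|---|---|---|
| ash | 0.500 | 11.4 | 88.8 |
| ash | 1.67 | 27.1 | 73.5 |
| ash | 3.00 | 30.6 | 66.9 |
| ash | 4.00 | 32.3 | 65.1 |
| ash | 6.00 | 32.8 | 65.6 |
| ash | 8.00 | 33.1 | 66.0 |
| elm | 0.625 | 27.3 | 69.2 |
| elm | 1.25 | 35.1 | 62.8 |
| elm | 2.08 | 37.4 | 59.5 |
| elm | 2.50 | 37.8 | 60.5 |
| elm | 3.00 | 38.3 | 60.8 |
| elm | 4.00 | 35.9 | 61.2 |

(scatter of a reading: 1 percentage point)

- summer: at 8.0 d raise the temperature by 20 K, then wait 2.5 d
- noon: at 8.0 d add free catalyst, 100% of the amount charged, then wait 2.5 d
- spring: at 8.0 d add partner, 100% of the amount charged, then wait 2.5 d
- midnight: change nothing and wait 2.5 d more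

1. target, in percent of the starting material first charged, at 8.0 d
2. which option adds most target ("none" when 2 percentage points or less is all one gets) (summer / noon / spring / midnight / none)
3. target present, in percent of the starting material first charged, after noon
4. target present, in percent of the starting material first charged, after midnight

- what is added takes up no volume worth counting
- the numbers in the tables scatter with a standard deviation of 1 percentage point
- a reading or a percentage of target counts all its forms, free or not

**Two ways.** The first way is the target column of ash, 33.1% at 8.00 d. The second is the separate starting-material column: 66.0% remains, so 34.0% has reacted. The two differ by 0.9 percentage points with a scatter of 1 point on each reading, so what reacts can be read as target, and the reckoning here commits to the target reading, 33.1%.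

**Rate drift.** Target in ash rises at 0.228 d⁻¹, as a fraction of the charge, up to 0.500 d, but at 0.00200 d⁻¹ between 4.00 d and 8.00 d, far less, while starting material falls from 88.8% to 66.0%. So the rate follows something other than starting material. These readings show no partner, and a reversible stop would look the same, so the wager here is that partner is lost until the reaction starves.

**Partner yield.** That wager needs one quantity: the partner yield, the target made per partner charged, c(target) at the plateau over the charged c(partner), 16.6% in ash at 0 °C. Elm, at 6 °C and with 0.050 M of starting material, reads 9.57% at 3.00 d, so the yield is held to the temperature and the starting-material charge of ash. Under the wager, noon and midnight add nothing, and spring, reckoned at that yield with 66.0% of starting material remaining, adds 33 points, which takes the flask to 66.2%.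

**Forecast.** The forecast gives 33% at 8.0 d, 33.2% after noon and 33% after midnight, and names spring. It reads an equilibrium: “Catalyst then only speeds the approach”. It expects 43% to 51% after spring, so the two reckonings name the same option and part on its size.

**Result.** At 8.0 d the flask holds 32.5% of target; noon leaves 32.5%, midnight leaves 32.5%, and spring is best, adding 28 points.

    starting material + free catalyst → catalyst intermediate A (k = 0.628 M⁻¹ min⁻¹, Ea = 41.0 kJ mol⁻¹)
    partner + catalyst intermediate A → catalyst intermediate B (k = 0.153 M⁻¹ min⁻¹, Ea = 47.0 kJ mol⁻¹)
    catalyst intermediate B → released group + catalyst intermediate C (k = 0.0974 min⁻¹, Ea = 87.0 kJ mol⁻¹)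
    catalyst intermediate C → free catalyst + target (k = 3.76 min⁻¹, Ea = 66.0 kJ mol⁻¹)
    partner + target ⇌ idle adduct A, settled at all times (K = 1.11 M⁻¹, ΔH = −39.0 kJ mol⁻¹)
    partner → decomposed reagent (k = 6.77 × 10⁻⁴ min⁻¹, Ea = 99.0 kJ mol⁻¹)
    partner + released group ⇌ idle adduct B, settled at all times (K = 6.74 M⁻¹, ΔH = −30.0 kJ mol⁻¹)
    scavenger + released group → scavenged by-product (k = 0.0152 M⁻¹ min⁻¹, Ea = 63.0 kJ mol⁻¹)
    (constants at 0 °C)

**Partner spent.** At 8.00 d free partner in the flask stands at 0.00832% of its charge, the limiting reagent, beside 0.168 M of decomposed reagent. The partner yield of 16.6% put 33 points on spring, where the flask gives 28 points. A neighbour flask charged with 0.080 M of partner reckons, by the same yield, 13.2% of target, and it holds 15.0%.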